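**Plan**

- Numbering: side-chain carbons C1 (carbonyl) to C8 (OCH2), as in the open-chain ester. Retrosynthetic cuts, in order: the lactone C1(=O)–O bond; both oxirane C–O bonds (C6–O, C7–O); C3–C4; the C8–O aryl ether bond; C7–C8 and C6–CH3.
- Forward: silylated but-3-yn-1-ol is methyl-aluminated and hydroxymethylated to the E-allylic alcohol, joined to 7-hydroxy-8-methoxycoumarin, desilylated, oxidised to the β,γ-unsaturated aldehyde and allylated with methyl 2-(bromomethyl)acrylate. The oxirane ring is made next and the lactone ring last.
- Enabling feature: before lactonisation the future ring oxygen on C4 is a free hydroxyl, one methylene (C5) away from the E-configured C6(Me)=C7H olefin. It can bind a metal peroxide and pass oxygen to one face of that olefin, which becomes the oxirane ring.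
- Stereochemistry: E geometry from syn carboalumination (it becomes the trans-oxirane); C4 from a chiral chromium allylation catalyst; C6 and C7 from a chiral bis-hydroxamate vanadium catalyst acting through the C4 alkoxide.

Key step: step 7

Remark: the sense of induction of the chiral chromium and vanadium catalysts is taken to be selectable through the ligand enantiomer; the descriptors given are those the target demands and are to be confirmed on a first small-scale run (MTPA esters for C4, both ligand antipodes for the oxirane).

**Route**

Step 1
Reactants: 1 but-3-yn-1-ol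
Product: 2 tert-butyl(but-3-yn-1-yloxy)dimethylsilane
Conditions: TBSCl, imidazole, CH2Cl2, 0 °C → rt
Reagents that add atoms: tert-butyldimethylsilyl chloride, CC(C)(C)[Si](C)(C)Cl
Why: Imidazole-promoted silylation of a primary alcohol (silyl ether protection) is routine and keeps this oxygen distinguishable from the allylic hydroxyl made in the next step.

Step 2
Reactants: 2 tert-butyl(but-3-yn-1-yloxy)dimethylsilane
Product: 5 (E)-5-(tert-butyldimethylsilyloxy)-3-methylpent-2-en-1-ol, via alkenyldimethylalane 3 (not isolated), via lithium alkenylalanate 4 (not isolated)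
Conditions: Me3Al, Cp2ZrCl2 (cat.), CH2Cl2, 0 °C → rt; n-BuLi, hexane/THF, −78 → 0 °C; (CH2O)n, THF, rt; aq. Rochelle salt
Reagents that add atoms: trimethylaluminium, C[Al](C)C; paraformaldehyde (formaldehyde source), C=O
Why: Zirconium-catalysed carboalumination (Negishi) adds Me–Al syn across the terminal alkyne with methyl on the internal carbon, which fixes the E-trisubstituted geometry, and the more nucleophilic alanate formed with n-BuLi is hydroxymethylated by formaldehyde with retention of that geometry.

Step 3
Reactants: 5 (E)-5-(tert-butyldimethylsilyloxy)-3-methylpent-2-en-1-ol; 6 7-hydroxy-8-methoxy-2H-chromen-2-one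
Product: 7 7-{[(E)-5-(tert-butyldimethylsilyloxy)-3-methylpent-2-en-1-yl]oxy}-8-methoxy-2H-chromen-2-one
Conditions: PPh3, DIAD, THF, 0 °C → rt
Reagents that add atoms: none
Why: Mitsunobu etherification joins the acidic 7-hydroxyl of the coumarin to the unhindered primary allylic carbon by direct SN2 displacement, without allylic transposition or change of olefin geometry.

Step 4
Reactants: 7 7-{[(E)-5-(tert-butyldimethylsilyloxy)-3-methylpent-2-en-1-yl]oxy}-8-methoxy-2H-chromen-2-one
Product: 8 7-{[(E)-5-hydroxy-3-methylpent-2-en-1-yl]oxy}-8-methoxy-2H-chromen-2-one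
Conditions: HF·pyridine, pyridine, THF, 0 °C → rt
Reagents that add atoms: none
Why: Fluoride-induced cleavage of the silyl ether under pyridine-buffered conditions should leave the acid-sensitive allyl aryl ether and the coumarin lactone untouched.

Step 5
Reactants: 8 7-{[(E)-5-hydroxy-3-methylpent-2-en-1-yl]oxy}-8-methoxy-2H-chromen-2-one
Product: 9 (E)-5-[(8-methoxy-2-oxo-2H-chromen-7-yl)oxy]-3-methylpent-3-enal
Conditions: Dess–Martin periodinane, NaHCO3, CH2Cl2, 0 °C → rt; filtered cold and used at once
Reagents that add atoms: none
Why: Dess–Martin oxidation under bicarbonate buffering is the standard non-basic way to a β,γ-unsaturated aldehyde, and the aldehyde is carried on at once so that the C3=C4 double bond has no opportunity to move into conjugation.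

Step 6
Reactants: 9 (E)-5-[(8-methoxy-2-oxo-2H-chromen-7-yl)oxy]-3-methylpent-3-enal; 10 methyl 2-(bromomethyl)prop-2-enoate
Product: 12 methyl (4R,6E)-4-hydroxy-8-[(8-methoxy-2-oxo-2H-chromen-7-yl)oxy]-6-methyl-2-methylideneoct-6-enoate, via trimethylsilyl ether 11 (not isolated)
Conditions: CrCl2 (10 mol%), chiral tridentate carbazole bis(oxazoline) ligand (12 mol%), i-Pr2NEt (30 mol%), Mn, TMSCl, THF, 0 °C → rt; then aq. citric acid, THF, 0 °C
Reagents that add atoms: none
Why: In this catalytic asymmetric Nozaki–Hiyama–Kishi-type 2-(alkoxycarbonyl)allylation the allylchromium(III) species generated from 10 adds through a closed six-membered transition state within the chiral bis(oxazoline) pocket to the Si face of the aldehyde, which sets C4 as R, while TMSCl turns the catalyst over and caps the alkoxide so that no lactone forms before the brief acidic work-up frees the hydroxyl.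

Step 7
Reactants: 12 methyl (4R,6E)-4-hydroxy-8-[(8-methoxy-2-oxo-2H-chromen-7-yl)oxy]-6-methyl-2-methylideneoct-6-enoate
Product: 13 methyl (4S)-4-hydroxy-5-[(2R,3R)-3-{[(8-methoxy-2-oxo-2H-chromen-7-yl)oxy]methyl}-2-methyloxiran-2-yl]-2-methylidenepentanoate
Conditions: VO(Oi-Pr)3 (2 mol%), chiral C2-symmetric bis-hydroxamic acid ligand derived from trans-cyclohexane-1,2-diamine (4 mol%), cumene hydroperoxide (1.5 equiv), toluene, 0 °C → rt
Reagents that add atoms: cumene hydroperoxide, CC(C)(OO)c1ccccc1
Why: Ligand exchange puts the C4 alkoxide and the alkylperoxide on the same bis-hydroxamate vanadium(V) centre, and the activated peroxide oxygen is then passed intramolecularly to the C6=C7 π bond one methylene away; the closest known reaction type is the vanadium/chiral bis-hydroxamic acid epoxidation of homoallylic alcohols, which descends from VO(acac)2/TBHP directed epoxidation. The oxirane ring closes by concerted, stereospecific syn [2+1] oxygen-atom transfer that makes both C–O bonds at once, so the E geometry becomes the trans arrangement of C5 and the aryloxymethyl carbon on the ring. C6 and C7 are thus set together: their relative configuration by the olefin geometry and their absolute configuration (2R,3R in oxirane numbering) by the olefin face that the C2-symmetric ligand leaves open, with the vanadium-bound (4R)-carbinol as a second, weaker control element, since an E-olefin without a cis substituent has only a small intrinsic bias in the vanadate chair; the required product has the oxirane oxygen anti to the C4 oxygen in the extended chain, and the ligand enantiomer that gives it is fixed by a small-scale run of both antipodes. The step needs site selectivity among three C=C bonds and π-face selectivity: only the trisubstituted olefin is electron-rich, whereas the acrylate C=CH2 (also homoallylic to the hydroxyl) and the coumarin C3=C4 bond are electron-poor and inert to the electrophilic metal peroxide. The methyl ester keeps the C4 hydroxyl free to bind vanadium until the oxirane is in place, and the low catalyst loading and ambient temperature should leave the resulting 3,4-epoxy alcohol unopened. The C4 descriptor changes from R to S only because the new oxirane carbon raises the CIP rank of C5; no bond at C4 is touched.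

Step 8
Reactants: 13 methyl (4S)-4-hydroxy-5-[(2R,3R)-3-{[(8-methoxy-2-oxo-2H-chromen-7-yl)oxy]methyl}-2-methyloxiran-2-yl]-2-methylidenepentanoate
Product: 14 (5S)-5-{[(2R,3R)-3-{[(8-methoxy-2-oxo-2H-chromen-7-yl)oxy]methyl}-2-methyloxiran-2-yl]methyl}-3-methylideneoxolan-2-one
Conditions: 1,3-dichloro-1,1,3,3-tetrabutyldistannoxane (5 mol%), toluene, 80 °C
Reagents that add atoms: none
Why: Distannoxane-catalysed transesterification closes the γ-lactone by 5-exo-trig attack of the C4 hydroxyl on the methyl ester under neutral conditions that should spare the oxirane and the methylene group, and since the C4–O bond is not broken all three stereocentres are carried over unchanged.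

**Compound list**

1 | but-3-yn-1-ol | C#CCCO | starting material
2 | tert-butyl(but-3-yn-1-yloxy)dimethylsilane | C#CCCO[Si](C)(C)C(C)(C)C | intermediate
3 | (E)-[4-(tert-butyldimethylsilyloxy)-2-methylbut-1-en-1-yl]dimethylalane | C[Al](C)/C=C(\C)CCO[Si](C)(C)C(C)(C)C | intermediate
4 | lithium (E)-butyl[4-(tert-butyldimethylsilyloxy)-2-methylbut-1-en-1-yl]dimethylalanate | [Li+].CCCC[Al-](C)(C)/C=C(\C)CCO[Si](C)(C)C(C)(C)C | intermediate
5 | (E)-5-(tert-butyldimethylsilyloxy)-3-methylpent-2-en-1-ol | OC/C=C(\C)CCO[Si](C)(C)C(C)(C)C | intermediate
6 | 7-hydroxy-8-methoxy-2H-chromen-2-one | COc1c(O)ccc2ccc(=O)oc12 | starting material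
7 | 7-{[(E)-5-(tert-butyldimethylsilyloxy)-3-methylpent-2-en-1-yl]oxy}-8-methoxy-2H-chromen-2-one | CC(C)(C)[Si](C)(C)OCC/C(C)=C/COc1ccc2ccc(=O)oc2c1OC | intermediate
8 | 7-{[(E)-5-hydroxy-3-methylpent-2-en-1-yl]oxy}-8-methoxy-2H-chromen-2-one | OCC/C(C)=C/COc1ccc2ccc(=O)oc2c1OC | intermediate
9 | (E)-5-[(8-methoxy-2-oxo-2H-chromen-7-yl)oxy]-3-methylpent-3-enal | O=CC/C(C)=C/COc1ccc2ccc(=O)oc2c1OC | intermediate
10 | methyl 2-(bromomethyl)prop-2-enoate | C=C(CBr)C(=O)OC | starting material
11 | methyl (4R,6E)-8-[(8-methoxy-2-oxo-2H-chromen-7-yl)oxy]-6-methyl-2-methylidene-4-(trimethylsilyloxy)oct-6-enoate | C=C(C[C@H](O[Si](C)(C)C)C/C(C)=C/COc1ccc2ccc(=O)oc2c1OC)C(=O)OC | intermediate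
12 | methyl (4R,6E)-4-hydroxy-8-[(8-methoxy-2-oxo-2H-chromen-7-yl)oxy]-6-methyl-2-methylideneoct-6-enoate | C=C(C[C@H](O)C/C(C)=C/COc1ccc2ccc(=O)oc2c1OC)C(=O)OC | intermediate
13 | methyl (4S)-4-hydroxy-5-[(2R,3R)-3-{[(8-methoxy-2-oxo-2H-chromen-7-yl)oxy]methyl}-2-methyloxiran-2-yl]-2-methylidenepentanoate | C=C(C[C@H](O)C[C@@]1(C)O[C@@H]1COc1ccc2ccc(=O)oc2c1OC)C(=O)OC | intermediate
14 | (5S)-5-{[(2R,3R)-3-{[(8-methoxy-2-oxo-2H-chromen-7-yl)oxy]methyl}-2-methyloxiran-2-yl]methyl}-3-methylideneoxolan-2-one | C=C1C[C@@H](C[C@@]2(C)O[C@@H]2COc2ccc3ccc(=O)oc3c2OC)OC1=O | target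

**Summary**

Total step count: 8. Longest linear sequence: 8 steps (1 → 14); 6 enters in step 3 and 10 in step 6.

Steps most likely to fail:

1. Step 7. The ligand and the resident C4 centre may oppose each other, so that oxygen is delivered with poor facial selectivity, or the vanadium Lewis acid may open the new oxirane with the neighbouring hydroxyl. The fallback sets out from 12 and replaces metal-directed delivery by reagent-controlled, non-directed dioxirane epoxidation (Shi epoxidation: fructose-derived ketone, Oxone, K2CO3-buffered MeCN/dimethoxymethane–water, 0 °C). E-trisubstituted olefins are the best substrate class for it and the electron-poor acrylate and coumarin olefins should not react. The ketone enantiomer is chosen from the spiro transition-state model. The fallback returns to the route at 13 without new intermediates.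

2. Step 6. The C3=C4 double bond of 9 may migrate into conjugation with the formyl group before carbon–carbon bond formation, or enantiofacial discrimination may be modest for this α-unbranched aldehyde. The fallback sets out from 9 and 10: an indium-mediated Barbier allylation in THF/water, which is fast, neutral and stops at the hydroxy ester, should give racemic methyl (6E)-4-hydroxy-8-[(8-methoxy-2-oxo-2H-chromen-7-yl)oxy]-6-methyl-2-methylideneoct-6-enoate F1. F1 is then put through the conditions of step 7, where the chiral vanadium catalyst serves as the resolving agent. The (4R)-enantiomer should be epoxidised on the required face, while the (4S)-enantiomer is left behind or ends as a diastereomeric epoxy alcohol that is removed by chromatography. The route is rejoined at 13, at the price of half the material.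

3. Step 8. The trisubstituted oxirane may be opened by the tin Lewis acid or by the free hydroxyl, or liberated methanol may add to the methylene lactone on prolonged heating. The fallback sets out from 13: the methyl ester is cleaved first (Me3SnOH, 1,2-dichloroethane, 60 °C) to (4S)-4-hydroxy-5-[(2R,3R)-3-{[(8-methoxy-2-oxo-2H-chromen-7-yl)oxy]methyl}-2-methyloxiran-2-yl]-2-methylidenepentanoic acid F2. The ring is then closed by carboxyl activation at low temperature (EDC·HCl, cat. DMAP, CH2Cl2, 0 °C), which arrives at 14.

**Further compounds**

F0 | step 7 | none | none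
F1 | step 6 | methyl (6E)-4-hydroxy-8-[(8-methoxy-2-oxo-2H-chromen-7-yl)oxy]-6-methyl-2-methylideneoct-6-enoate (racemate) | C=C(CC(O)C/C(C)=C/COc1ccc2ccc(=O)oc2c1OC)C(=O)OC
F2 | step 8 | (4S)-4-hydroxy-5-[(2R,3R)-3-{[(8-methoxy-2-oxo-2H-chromen-7-yl)oxy]methyl}-2-methyloxiran-2-yl]-2-methylidenepentanoic acid | C=C(C[C@H](O)C[C@@]1(C)O[C@@H]1COc1ccc2ccc(=O)oc2c1OC)C(=O)O
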